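If J and Q did nothing but give G, the autumn flask would climb towards its 0.0800 M of J, yet at 17 h it reads 0.03183 M, less than that.

| flask | J | Q | G | time |
|---|---|---|---|---|
| autumn | 0.0800 M | 0.0960 M |  |  |
| midnight | 0.0800 M | 0.0960 M | 0.0400 M |  |
| winter | 0.0800 M | 0.140 M |  |  |
| summer | 0.160 M | 0.0960 M |  |  |
| dusk | 0.400 M | 0.480 M |  | 17 h |

- autumn run (time / h: [G] / M): 3.4: 0.01785; 6.8: 0.02541; 10: 0.02872; 14: 0.03099; 17: 0.03183
- midnight run (time / h: [G] / M): 3.4: 0.05455; 6.8: 0.05839; 10: 0.05969; 14: 0.06031; 17: 0.05965
- winter run (time / h: [G] / M): 3.4: 0.02983; 6.8: 0.03786; 10: 0.04079; 14: 0.04164; 17: 0.04203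
- summer run (time / h: [G] / M): 3.4: 0.03017; 6.8: 0.04009; 10: 0.04419; 14: 0.04655; 17: 0.04741

(scatter of a reading: 2 × 10⁻⁴ M)

- Overall: J + Q -> G.
- Constant volume, constant temperature.
- "The second partner" is Q.
- An order is taken over about fifteen percent of the charge, up and down.

- order of the initial rate in [J], near the charge of the autumn run, the rate being that where two percent of its J are G (one fixed amount of G, the same in the runs compared)
- order of the initial rate in [Q], near the charge of the autumn run, the rate being that where two percent of its J are G
- G in the dusk run at 17 h, as a share of the J charged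

Try a clock. Over the first interval of a run, divide the mean rate by [J] and by [Q] squared, both taken midway through the G made. This constant k, my trial rate constant9.74 M⁻² h⁻¹, reads:

autumn 9.74 M⁻² h⁻¹; winter 8.62 M⁻² h⁻¹; summer 9.35 M⁻² h⁻¹

So I take first order in J and second in Q. Winter reads lower than autumn, a gap I leave open. Over the first interval the midnight flask, charged with G, gained less than autumn, so I suppose that G is lost. If that loss goes as [G][Q], the midnight shortfall gives its ratio to k:

ρ = 0.0286 M

The lifetime of J is τ = 1/(k[Q] squared): 11.1 h at the autumn charge, 0.446 h at the dusk charge.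

Now two extreme dusk flasks. In the first, making and loss keep step, and dusk repeats the autumn share, 39.8%. But with the charge 5.00 times autumn's, my making speeds up per molecule by the square of that and the loss by that factor alone, so dusk should lie higher. In the second, no G is lost until growth stops, where [J][Q] = ρ[G]. That comes at 0.334 M of G, a share of 83.6% of J, the limiting reagent. There τ is 4.84 h, so 17 h holds 3.51 lifetimes, and dusk has time to get there. Lost G pulls the real flask below that, so I commit to the mean of the two, 61.7%.

The forecast gave 0.9, 1.7 and 68%, higher than my share, holding that dusk “should be fully equilibrated by 17 h”.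

The flask gives 1.0, 2.1 and 61.7%, after 38.1 lifetimes counted at the dusk charge.

    J + 2 Q → G + Q (11.95 M⁻² h⁻¹)
    G + Q → L (0.3305 M⁻¹ h⁻¹)
    2 Q → Oz (0.1541 M⁻¹ h⁻¹)

Where the same amount has been made, the midnight rate is 0.83 of the autumn rate. Now carry k to the winter flask. Midway through a quarter of its J, [Q] is 0.130 M, so τ is 6.07 h, and τ times the logarithm of 4/3 gives 1.75 h. The winter flask reaches that quarter at 1.63 h.

Readings and results were generated by integration for an exercise, noise included.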